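**Strategy**

The oxane ring (O1, C2 to C6) is disconnected at C5–C6. C6 is an unsubstituted methylene on the ring oxygen, hence a latent formaldehyde-derived oxocarbenium carbon; C5 is a tertiary carbon whose side chain starts with two sp3 carbons, hence the γ-terminus of an allylsilane. An intramolecular Hosomi–Sakurai cyclisation of the acyclic (2-methoxyethoxy)methyl ether of a Morita–Baylis–Hillman alcohol closes the ring, sets C5 trans to C2 through a diequatorial chair, and leaves a vinyl group at C5 for B-alkyl Suzuki coupling with an (E,E)-trienyl iodide. C2 is set by an asymmetric Morita–Baylis–Hillman reaction, which also delivers the acrylate.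

Key step: step 5

Assumption: (E)-geranylacetone (10) is bought as the single (E)-isomer.

**Route**

Step 1
Reactants: 1 pent-4-enal; 2 allyltrimethylsilane
Product: 3 (4E)-6-(trimethylsilyl)hex-4-enal (E isomer expected to predominate; any Z isomer is carried along)
Conditions: second-generation Grubbs catalyst RuCl2(H2IMes)(PCy3)(=CHPh) (2 mol %), 2 (3 equiv), CH2Cl2, 40 °C
Reagents that add atoms: none
Why: Olefin cross-metathesis of two unhindered terminal alkenes with the silane in excess should give the allylsilane, whose alkene geometry is irrelevant because step 5 erases it; the silane is introduced before the acrylate exists because a diene carrying both the terminal alkene and the acrylate would close to a cyclopentene by ring-closing metathesis.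

Step 2
Reactants: 3 (4E)-6-(trimethylsilyl)hex-4-enal; 4 1,1,1,3,3,3-hexafluoropropan-2-yl prop-2-enoate (hexafluoroisopropyl acrylate)
Product: 5 1,1,1,3,3,3-hexafluoropropan-2-yl (3R,6E)-3-hydroxy-2-methylidene-8-(trimethylsilyl)oct-6-enoate
Conditions: β-isocupreidine (10 mol %), DMF, –55 °C
Reagents that add atoms: none
Why: Asymmetric Morita–Baylis–Hillman reaction, in which the quinuclidine nitrogen adds to the activated acrylate and the phenolic OH of the catalyst hydrogen-bonds to the aldolate so that only the betaine leading to the (R)-alcohol eliminates quickly; this carbinol carbon becomes C2 of the target.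

Step 3
Reactants: 5 hexafluoroisopropyl ester
Product: 6 methyl (3R,6E)-3-hydroxy-2-methylidene-8-(trimethylsilyl)oct-6-enoate
Conditions: MeOH, Et3N, 0 °C to rt
Reagents that add atoms: methanol, CO
Why: Transesterification of the activated hexafluoroisopropyl ester proceeds under mild amine base without touching the carbinol stereocenter or the allylsilane.

Step 4
Reactants: 6 methyl ester
Product: 7 methyl (3R,6E)-3-[(2-methoxyethoxy)methoxy]-2-methylidene-8-(trimethylsilyl)oct-6-enoate
Conditions: MEMCl, iPr2NEt, CH2Cl2, 0 °C to rt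
Reagents that add atoms: (2-methoxyethoxy)methyl chloride, COCCOCCl
Why: O-alkylation of the secondary alcohol by the reactive α-chloro ether under a non-nucleophilic base gives the mixed formaldehyde acetal whose methylene carbon will become C6; acrylate and allylsilane are inert to these conditions.

Step 5
Reactants: 7 (2-methoxyethoxy)methyl ether
Product: 9 methyl 2-[(2R,5R)-5-ethenyloxan-2-yl]prop-2-enoate, via oxocarbenium ion 8 (not isolated)
Conditions: TiCl4 (2.5 equiv), 2,6-di-tert-butyl-4-methylpyridine, CH2Cl2, –78 °C; aq. NaHCO3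
Reagents that add atoms: none
Why: TiCl4 is held in a chelate by the two oxygens of the 2-methoxyethoxy arm, so the acetal ionises to the alkoxymethyl cation CH2=O+ on the future ring oxygen (8), and the γ-carbon of the allylsilane (future C5) adds to this carbon (future C6) with loss of the silyl group as Me3SiCl, which unveils the vinyl group. The closest known reaction type is the intramolecular Hosomi–Sakurai reaction of allylsilanes with alkoxymethyl ethers, which gives 3-vinyltetrahydropyrans. The six-membered oxane closes in a 6-endo-trig mode with respect to the C=O+ bond and in an exo mode with respect to the allylsilane C=C bond. The new stereocenter C5 is controlled by the existing C2 stereocenter through a chair transition state in which the acrylate-bearing C2 substituent and the reacting alkene both sit equatorial, which should give the 2,5-trans (2R,5R) ring; E and Z allylsilane converge because the alkene geometry is lost. The step needs ionisation towards the ring oxygen rather than loss of the whole acetal, which the bidentate arm should secure, and chemoselectivity over the acrylate and the allylic C2–O bond, which the electron-poor 1,1-disubstituted alkene and the low temperature should secure.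

Step 6
Reactants: 10 (5E)-6,10-dimethylundeca-5,9-dien-2-one ((E)-geranylacetone)
Product: 12 (5E)-6,10-dimethylundeca-5,9-dien-1-yne, via enol diethyl phosphate 11 (not isolated)
Conditions: LiN(iPr)2 (1.05 equiv), THF, –78 °C; ClP(O)(OEt)2, –78 °C to rt; LiN(iPr)2 (2.3 equiv), –78 °C to rt; H2O
Reagents that add atoms: none
Why: Kinetic deprotonation at the methyl group, O-phosphorylation of the enolate and base-induced elimination of the terminal enol phosphate convert the methyl ketone into the terminal alkyne without touching the trisubstituted alkenes.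

Step 7
Reactants: 12 (5E)-6,10-dimethylundeca-5,9-dien-1-yne
Product: 14 (1E,5E)-1-iodo-2,6,10-trimethylundeca-1,5,9-triene, via alkenylalane 13 (not isolated)
Conditions: Me3Al (2 equiv), Cp2ZrCl2 (0.25 equiv), CH2Cl2, 0 °C to rt; then I2, THF, –30 to 0 °C
Reagents that add atoms: trimethylaluminium, C[Al](C)C; iodine, II
Why: Negishi zirconium-catalysed carboalumination adds methyl and aluminium syn across the alkyne with aluminium at the terminal carbon, and iodinolysis with retention fixes the (E)-trisubstituted alkene.

Step 8
Reactants: 9 methyl 2-[(2R,5R)-5-ethenyloxan-2-yl]prop-2-enoate; 14 (1E,5E)-1-iodo-2,6,10-trimethylundeca-1,5,9-triene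
Product: 16 methyl 2-[(2R,5S)-5-[(3E,7E)-4,8,12-trimethyltrideca-3,7,11-trien-1-yl]oxan-2-yl]prop-2-enoate, via B-alkyl-9-BBN 15 (not isolated)
Conditions: 9-BBN-H (1.2 equiv), THF, 0 °C to rt; then 14, PdCl2(dppf) (5 mol %), AsPh3, Cs2CO3, DMF/THF/H2O, rt
Reagents that add atoms: none
Why: 9-BBN should add anti-Markovnikov to the monosubstituted vinyl group in preference to the electron-poor conjugated acrylate, and the B-alkyl Suzuki–Miyaura coupling joins the primary alkylborane to the alkenyl iodide with retention of the E geometry; no stereocenter is involved.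

Step 9
Reactants: 16 methyl ester
Product: 17 rhopaloic acid A, 2-[(2R,5S)-5-[(3E,7E)-4,8,12-trimethyltrideca-3,7,11-trien-1-yl]oxan-2-yl]prop-2-enoic acid
Conditions: LiOH·H2O, THF/MeOH/H2O, rt; then 1 M HCl to pH 3
Reagents that add atoms: lithium hydroxide, [Li+].[OH-]
Why: Saponification of the methyl ester by acyl substitution leaves the C2 and C5 stereocenters and the alkenes untouched, and acidification gives the free acid.

**Compound list**

1 | pent-4-enal | C=CCCC=O | starting material
2 | allyltrimethylsilane | C=CC[Si](C)(C)C | starting material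
3 | (4E)-6-(trimethylsilyl)hex-4-enal | O=CCC/C=C/C[Si](C)(C)C | intermediate
4 | 1,1,1,3,3,3-hexafluoropropan-2-yl prop-2-enoate | C=CC(=O)OC(C(F)(F)F)C(F)(F)F | starting material
5 | 1,1,1,3,3,3-hexafluoropropan-2-yl (3R,6E)-3-hydroxy-2-methylidene-8-(trimethylsilyl)oct-6-enoate | C[Si](C)(C)C/C=C/CC[C@@H](O)C(=C)C(=O)OC(C(F)(F)F)C(F)(F)F | intermediate
6 | methyl (3R,6E)-3-hydroxy-2-methylidene-8-(trimethylsilyl)oct-6-enoate | C[Si](C)(C)C/C=C/CC[C@@H](O)C(=C)C(=O)OC | intermediate
7 | methyl (3R,6E)-3-[(2-methoxyethoxy)methoxy]-2-methylidene-8-(trimethylsilyl)oct-6-enoate | C[Si](C)(C)C/C=C/CC[C@@H](OCOCCOC)C(=C)C(=O)OC | intermediate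
8 | oxocarbenium ion, [(3R,6E)-1-methoxy-2-methylidene-1-oxo-8-(trimethylsilyl)oct-6-en-3-yl](methylidene)oxonium | C[Si](C)(C)C/C=C/CC[C@@H]([O+]=C)C(=C)C(=O)OC | intermediate (not isolated)
9 | methyl 2-[(2R,5R)-5-ethenyloxan-2-yl]prop-2-enoate (2,5-trans) | C=C(C(=O)OC)[C@H]1CC[C@H](C=C)CO1 | intermediate
10 | (5E)-6,10-dimethylundeca-5,9-dien-2-one | CC(=O)CC/C=C(\C)CCC=C(C)C | starting material
11 | diethyl (5E)-6,10-dimethylundeca-1,5,9-trien-2-yl phosphate | C=C(OP(=O)(OCC)OCC)CC/C=C(\C)CCC=C(C)C | intermediate (not isolated)
12 | (5E)-6,10-dimethylundeca-5,9-dien-1-yne | C#CCC/C=C(\C)CCC=C(C)C | intermediate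
13 | dimethyl[(1E,5E)-2,6,10-trimethylundeca-1,5,9-trien-1-yl]alumane | C[Al](C)/C=C(\C)CC/C=C(\C)CCC=C(C)C | intermediate (not isolated)
14 | (1E,5E)-1-iodo-2,6,10-trimethylundeca-1,5,9-triene | I/C=C(\C)CC/C=C(\C)CCC=C(C)C | intermediate
15 | methyl 2-[(2R,5S)-5-[2-(9-borabicyclo[3.3.1]nonan-9-yl)ethyl]oxan-2-yl]prop-2-enoate | C=C(C(=O)OC)[C@H]1CC[C@H](CCB2C3CCCC2CCC3)CO1 | intermediate (not isolated)
16 | methyl 2-[(2R,5S)-5-[(3E,7E)-4,8,12-trimethyltrideca-3,7,11-trien-1-yl]oxan-2-yl]prop-2-enoate | C=C(C(=O)OC)[C@H]1CC[C@H](CC/C=C(\C)CC/C=C(\C)CCC=C(C)C)CO1 | intermediate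
17 | rhopaloic acid A, 2-[(2R,5S)-5-[(3E,7E)-4,8,12-trimethyltrideca-3,7,11-trien-1-yl]oxan-2-yl]prop-2-enoic acid | C=C(C(=O)O)[C@H]1CC[C@H](CC/C=C(\C)CC/C=C(\C)CCC=C(C)C)CO1 | target

**Step count**

Total: 9 steps. Longest linear sequence: 7 steps (steps 1 to 5, 8 and 9); steps 6 and 7 make the side-chain fragment.

**Steps most likely to fail**

1. Step 5. The acetal may ionise in the wrong direction and lose the whole protecting group, chloride may attack the allylic ether or the acrylate, the allylsilane may be protodesilylated, or facial selectivity in the ring closure may be poor. The fallback forms the same C5–C6 bond by a radical addition–fragmentation without Lewis acid; it sets out from 1 and comes back at 9. Cross-metathesis of 1 with allyl phenyl sulfone (second-generation Grubbs catalyst RuCl2(H2IMes)(PCy3)(=CHPh), CH2Cl2, 40 °C) should give (4E)-6-(benzenesulfonyl)hex-4-enal F1. The reaction of step 2 should then give 1,1,1,3,3,3-hexafluoropropan-2-yl (3R,6E)-8-(benzenesulfonyl)-3-hydroxy-2-methylideneoct-6-enoate F2, and methanolysis as in step 3 should give methyl (3R,6E)-8-(benzenesulfonyl)-3-hydroxy-2-methylideneoct-6-enoate F3. O-Alkylation with chloromethyl phenyl selenide (iPr2NEt, NaI, CH2Cl2) should give methyl (3R,6E)-8-(benzenesulfonyl)-2-methylidene-3-[(phenylselanyl)methoxy]oct-6-enoate F4. Slow addition of Bu3SnH with AIBN in dilute benzene at 80 °C should generate the alkoxymethyl radical, which closes the oxane in a 6-exo-trig mode onto the allyl sulfone through a chair and expels the phenylsulfonyl radical to give 9.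

2. Step 8. Transmetalation of the B-alkyl group may be slow, so that protodeboronation, β-hydride elimination or palladium hydride chemistry at the acrylate takes over. The fallback replaces the boron-to-palladium transfer by an organozinc coupling; it sets out from 15 and comes back at 16. Oxidation of 15 with NaBO3·4H2O in THF/H2O should give methyl 2-[(2R,5R)-5-(2-hydroxyethyl)oxan-2-yl]prop-2-enoate F5. Treatment with I2, PPh3 and imidazole in CH2Cl2 should give methyl 2-[(2R,5R)-5-(2-iodoethyl)oxan-2-yl]prop-2-enoate F6. Zinc dust with LiCl in THF should insert to give the alkylzinc iodide, iodo{2-[(3R,6R)-6-(3-methoxy-3-oxoprop-1-en-2-yl)oxan-3-yl]ethyl}zinc F7, which is not isolated and is coupled with 14 under Pd(PPh3)4 catalysis (Negishi coupling) to give 16.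

3. Step 2. Enantioselectivity may be insufficient for this unbranched aldehyde, and conversion may be low because the product is acylated by a second molecule of the activated acrylate. The fallback gives up asymmetric catalysis for a racemic synthesis with resolution; it sets out from 3 and comes back at 6. Reaction of 3 with methyl acrylate and DABCO (MeOH, rt) should give racemic methyl (6E)-3-hydroxy-2-methylidene-8-(trimethylsilyl)oct-6-enoate F8 directly. Preparative chromatography on a chiral stationary phase then separates 6 from its enantiomer, methyl (3S,6E)-3-hydroxy-2-methylidene-8-(trimethylsilyl)oct-6-enoate F9, which is discarded.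

**Further compounds**

F1 | step 5 | (4E)-6-(benzenesulfonyl)hex-4-enal | O=CCC/C=C/CS(=O)(=O)c1ccccc1
F2 | step 5 | 1,1,1,3,3,3-hexafluoropropan-2-yl (3R,6E)-8-(benzenesulfonyl)-3-hydroxy-2-methylideneoct-6-enoate | O=S(=O)(C/C=C/CC[C@@H](O)C(=C)C(=O)OC(C(F)(F)F)C(F)(F)F)c1ccccc1
F3 | step 5 | methyl (3R,6E)-8-(benzenesulfonyl)-3-hydroxy-2-methylideneoct-6-enoate | O=S(=O)(C/C=C/CC[C@@H](O)C(=C)C(=O)OC)c1ccccc1
F4 | step 5 | methyl (3R,6E)-8-(benzenesulfonyl)-2-methylidene-3-[(phenylselanyl)methoxy]oct-6-enoate | O=S(=O)(C/C=C/CC[C@@H](OC[Se]c1ccccc1)C(=C)C(=O)OC)c1ccccc1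
F5 | step 8 | methyl 2-[(2R,5R)-5-(2-hydroxyethyl)oxan-2-yl]prop-2-enoate | C=C(C(=O)OC)[C@H]1CC[C@H](CCO)CO1
F6 | step 8 | methyl 2-[(2R,5R)-5-(2-iodoethyl)oxan-2-yl]prop-2-enoate | C=C(C(=O)OC)[C@H]1CC[C@H](CCI)CO1
F7 | step 8 | iodo{2-[(3R,6R)-6-(3-methoxy-3-oxoprop-1-en-2-yl)oxan-3-yl]ethyl}zinc | C=C(C(=O)OC)[C@H]1CC[C@H](CC[Zn]I)CO1
F8 | step 2 | racemic methyl (6E)-3-hydroxy-2-methylidene-8-(trimethylsilyl)oct-6-enoate | C[Si](C)(C)C/C=C/CCC(O)C(=C)C(=O)OC
F9 | step 2 | methyl (3S,6E)-3-hydroxy-2-methylidene-8-(trimethylsilyl)oct-6-enoate | C[Si](C)(C)C/C=C/CC[C@H](O)C(=C)C(=O)OC
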